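**Retrosynthetic overview** (chain numbered C1 on guaiacyl ring A to C7 on catechol ring B; ring B atoms C1'–C6', C1' on C7)
- The strategy rests on ring B, a 1,2,4-trisubstituted benzene whose adjacent free hydroxyls at C3' and C4' must stay distinct from the C3 methyl ether of ring A. Ring B is therefore built last, with its two oxygens arriving as acid-labile silyl ethers.
- Target ⇒ pentaacetate ⇒ pentaol ⇒ syn-acetonide triphenol. The C3/C5 acetates are set apart from the three phenols by peracetylation and selective aryl deacetylation. The C7 carbonyl is removed by hydrogenolysis while the acetonide still masks the diol.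
- Ring B ⇒ [4+2] cycloaddition of a C7 terminal ynone with 2,3-bis(trimethylsilyloxy)buta-1,3-diene, then dehydrogenation (bonds C1'–C2' and C5'–C6').
- Ynone ⇒ C7 tert-butyl ester (partial reduction, ethynyl addition, oxidation). C1–C2 ⇒ Wittig reaction between the O-benzylvanillyl ylide and the aldehyde of the commercial syn-acetonide alcohol, which supplies both stereocentres (C3, C5).
- Ring order: ring A and the 1,3-dioxane are bought; ring B is the only ring formed (step 8); the dioxane is opened in step 10.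

Key step: step 8

Remark on the chemistry (assumption): compounds 6, 8, 11 and 18 are stereoisomer mixtures at positions that are erased later (alkene geometry, carbinol carbons), and on the catalyst in step 9 the benzyl ether is taken to cleave before the carbonyl group is reduced; the opposite order leads to the same product.

**Step 1**
Reactants: 1 (4-benzyloxy-3-methoxyphenyl)methanol
Product: 2 [(4-benzyloxy-3-methoxyphenyl)methyl]triphenylphosphonium bromide
Conditions: PPh3·HBr, MeCN, reflux; precipitate with Et2O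
Reagents that add atoms: triphenylphosphine hydrobromide, [Br-].[PH+](c1ccccc1)(c1ccccc1)c1ccccc1
Why: Acid-promoted ionisation of the electron-rich 4-alkoxybenzylic alcohol and capture of the benzylic electrophile by PPh3 gives the salt directly (benzylic phosphonium salt formation), the aryl benzyl ether being inert to this weak acid.

**Step 2**
Reactants: 3 tert-butyl 2-[(4R,6S)-6-(hydroxymethyl)-2,2-dimethyl-1,3-dioxan-4-yl]acetate
Product: 4 tert-butyl 2-[(4R,6S)-6-formyl-2,2-dimethyl-1,3-dioxan-4-yl]acetate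
Conditions: TEMPO (cat.), KBr (cat.), NaOCl, NaHCO3, CH2Cl2–H2O, 0 °C
Reagents that add atoms: none
Why: Anelli oxidation (TEMPO/NaOCl) converts the primary alcohol to the aldehyde at buffered pH, leaving acetonide and tert-butyl ester intact; the cis-diequatorial dioxane is the thermodynamically favoured isomer, so the α-alkoxy centre has no drive to epimerise.

**Step 3**
Reactants: 2 benzylic phosphonium bromide; 4 acetonide aldehyde
Product: 6 tert-butyl 2-[(4R,6S)-6-[2-(4-benzyloxy-3-methoxyphenyl)ethenyl]-2,2-dimethyl-1,3-dioxan-4-yl]acetate (E/Z mixture), via ylide 5 (not isolated)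
Conditions: 2, NaN(SiMe3)2, THF, 0 °C; then 4, −78 °C→rt
Reagents that add atoms: none
Why: Wittig olefination by the semi-stabilised benzylic ylide forms the C1–C2 bond at low temperature without disturbing the adjacent stereocentre; the alkene geometry is irrelevant because the next step saturates it.

**Step 4**
Reactants: 6 styrenyl ester (E/Z mixture)
Product: 7 tert-butyl 2-[(4R,6R)-6-[2-(4-benzyloxy-3-methoxyphenyl)ethyl]-2,2-dimethyl-1,3-dioxan-4-yl]acetate
Conditions: p-TsNHNH2 (excess, portionwise), NaOAc, DME–H2O, reflux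
Reagents that add atoms: none
Why: Diimide reduction transfers two hydrogens to the C1=C2 bond in a concerted syn fashion and, unlike hydrogenation over palladium, cannot cleave the aryl benzyl ether or the allylic C3–O bond (the descriptor at dioxane C6 changes by priority only).

**Step 5**
Reactants: 7 saturated tert-butyl ester
Product: 9 2-[(4R,6R)-6-[2-(4-benzyloxy-3-methoxyphenyl)ethyl]-2,2-dimethyl-1,3-dioxan-4-yl]acetaldehyde, via aluminium hemiacetal 8 (not isolated)
Conditions: i-Bu2AlH (1.2 equiv), PhMe, −78 °C; MeOH, then aq. KNaC4H4O6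
Reagents that add atoms: none
Why: Partial ester reduction with i-Bu2AlH stops at the tetrahedral aluminium hemiacetal 8, held by the bulky tert-butoxy group and chelation to the β-oxygen, which releases the aldehyde only on aqueous work-up.

**Step 6**
Reactants: 9 C7 aldehyde; 10 ethynylmagnesium bromide
Product: 11 (2RS)-1-[(4S,6R)-6-[2-(4-benzyloxy-3-methoxyphenyl)ethyl]-2,2-dimethyl-1,3-dioxan-4-yl]but-3-yn-2-ol
Conditions: HC≡CMgBr (2.5 equiv), THF, −78→0 °C; sat. aq. NH4Cl
Reagents that add atoms: ethynylmagnesium bromide (10), C#C[Mg]Br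
Why: Grignard 1,2-addition of the acetylide to the aldehyde gives the propargylic alcohol; the new carbinol centre forms without control and is erased in the next step.

**Step 7**
Reactants: 11 propargylic alcohol (epimer mixture)
Product: 12 1-[(4R,6R)-6-[2-(4-benzyloxy-3-methoxyphenyl)ethyl]-2,2-dimethyl-1,3-dioxan-4-yl]but-3-yn-2-one
Conditions: Dess–Martin periodinane, NaHCO3, CH2Cl2, 0 °C→rt; use promptly
Reagents that add atoms: none
Why: Dess–Martin oxidation of the secondary propargylic alcohol under buffered, non-basic conditions should give the terminal ynone without β-elimination of the C5 oxygen.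

**Step 8**
Reactants: 12 syn-acetonide terminal ynone; 13 2,3-bis(trimethylsilyloxy)buta-1,3-diene
Product: 15 1-[3,4-bis(trimethylsilyloxy)phenyl]-2-[(4R,6R)-6-[2-(4-benzyloxy-3-methoxyphenyl)ethyl]-2,2-dimethyl-1,3-dioxan-4-yl]ethan-1-one, via cyclohexadiene cycloadduct 14 (not isolated)
Conditions: 13 (3 equiv), BHT (cat.), PhMe, 100 °C, sealed tube; strip volatiles and excess 13 in vacuo; DDQ (1.0 equiv), PhMe, 0 °C; filter, use crude
Reagents that add atoms: 2,3-bis(trimethylsilyloxy)buta-1,3-diene (13), C=C(O[Si](C)(C)C)C(=C)O[Si](C)(C)C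
Why: A concerted, thermally allowed [4+2] cycloaddition between the electron-rich diene 13 and the electron-poor ynone 12 forms the C1'–C2' and C5'–C6' bonds in one event and gives the 1,4-cyclohexadiene 14, from which DDQ abstracts hydride at a doubly allylic CH2 before proton loss gives the arene. The closest known reaction type is the Diels–Alder reaction of 2,3-bis(silyloxy)buta-1,3-dienes with acetylenic dienophiles followed by dehydrogenation of the adduct to a catechol bis(silyl ether). Ring B is closed by intermolecular cycloaddition of the diene termini across the alkyne, so the carbonyl-bearing alkyne carbon becomes C1' and the two silyloxy carbons become C3' and C4', meta and para to C7. No stereocentre is created, and C3 and C5 are remote from the reacting atoms and not epimerisable under neutral thermal conditions. Regioselectivity is not an issue because the diene is constitutionally symmetric; the step needs chemoselective dehydrogenation of 14 over the benzylic C1–H bonds and benzyl ether of ring A, which the aromatisation driving force should secure once excess diene is removed and one equivalent of DDQ is used at 0 °C. The ring B oxygens arrive as trimethylsilyl ethers that fall off by methanolysis, leaving the methyl ether of ring A untouched.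

**Step 9**
Reactants: 15 bis(trimethylsilyl) catechol aryl ketone (crude)
Product: 19 4-{2-[(4S,6R)-6-[2-(4-hydroxy-3-methoxyphenyl)ethyl]-2,2-dimethyl-1,3-dioxan-4-yl]ethyl}benzene-1,2-diol, via catechol ketone 16 (not isolated), via debenzylated ketone 17 (not isolated), via benzylic carbinol 18 (not isolated)
Conditions: MeOH–EtOAc, AcOH (2 equiv), rt, 30 min; then H2 (3 atm), 10% Pd/C, rt
Reagents that add atoms: none
Why: Methanolysis frees the catechol, then palladium-catalysed hydrogenolysis cleaves the aryl benzyl ether and takes the para-hydroxy-activated aryl ketone through carbinol 18 to the methylene group (benzylic hydrogenolysis), while the intact acetonide keeps the C3 oxygen from adding to C7.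

**Step 10**
Reactants: 19 syn-acetonide triphenol
Product: 20 (3R,5S)-7-(3,4-dihydroxyphenyl)-1-(4-hydroxy-3-methoxyphenyl)heptane-3,5-diol
Conditions: 1 M aq. HCl, THF, rt, degassed, under Ar
Reagents that add atoms: none
Why: Acid-catalysed acetal hydrolysis releases the syn-1,3-diol; only the ketal C–O bonds break, so C3 and C5 keep their configuration.

**Step 11**
Reactants: 20 pentaol
Product: 21 (3R,5S)-1-(4-acetoxy-3-methoxyphenyl)-7-(3,4-diacetoxyphenyl)heptane-3,5-diyl diacetate
Conditions: Ac2O (excess), pyridine, DMAP (cat.), 0 °C→rt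
Reagents that add atoms: acetic anhydride, CC(=O)OC(C)=O
Why: Exhaustive DMAP-catalysed O-acylation converts all five hydroxyls to acetates with retention at C3 and C5, since no bond to either stereocentre is broken.

**Step 12**
Reactants: 21 pentaacetate
Product: 22 (3R,5S)-7-(3,4-dihydroxyphenyl)-1-(4-hydroxy-3-methoxyphenyl)heptane-3,5-diyl diacetate
Conditions: NH4OAc (10 equiv), MeOH–H2O (4:1), rt, under Ar
Reagents that add atoms: none
Why: Chemoselective transesterification: aryl acetates, with a phenoxide leaving group, undergo NH4OAc-mediated methanolysis far faster than secondary alkyl acetates, so the three phenols should be released while the C3 and C5 acetates remain.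

**Compound list**
1 | (4-benzyloxy-3-methoxyphenyl)methanol | COc1cc(CO)ccc1OCc1ccccc1 | starting material
2 | [(4-benzyloxy-3-methoxyphenyl)methyl]triphenylphosphonium bromide | COc1cc(C[P+](c2ccccc2)(c2ccccc2)c2ccccc2)ccc1OCc1ccccc1.[Br-] | intermediate
3 | tert-butyl 2-[(4R,6S)-6-(hydroxymethyl)-2,2-dimethyl-1,3-dioxan-4-yl]acetate | OC[C@@H]1C[C@H](CC(=O)OC(C)(C)C)OC(C)(C)O1 | starting material
4 | tert-butyl 2-[(4R,6S)-6-formyl-2,2-dimethyl-1,3-dioxan-4-yl]acetate | O=C[C@@H]1C[C@H](CC(=O)OC(C)(C)C)OC(C)(C)O1 | intermediate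
5 | [(4-benzyloxy-3-methoxyphenyl)methylidene]triphenylphosphorane (ylide) | COc1cc(C=P(c2ccccc2)(c2ccccc2)c2ccccc2)ccc1OCc1ccccc1 | intermediate
6 | tert-butyl 2-[(4R,6S)-6-[2-(4-benzyloxy-3-methoxyphenyl)ethenyl]-2,2-dimethyl-1,3-dioxan-4-yl]acetate (E/Z mixture) | COc1cc(C=C[C@@H]2C[C@H](CC(=O)OC(C)(C)C)OC(C)(C)O2)ccc1OCc1ccccc1 | intermediate
7 | tert-butyl 2-[(4R,6R)-6-[2-(4-benzyloxy-3-methoxyphenyl)ethyl]-2,2-dimethyl-1,3-dioxan-4-yl]acetate | COc1cc(CC[C@@H]2C[C@H](CC(=O)OC(C)(C)C)OC(C)(C)O2)ccc1OCc1ccccc1 | intermediate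
8 | {2-[(4R,6R)-6-[2-(4-benzyloxy-3-methoxyphenyl)ethyl]-2,2-dimethyl-1,3-dioxan-4-yl]-1-tert-butoxyethoxy}bis(2-methylpropyl)alumane (aluminium hemiacetal, epimer mixture) | COc1cc(CC[C@@H]2C[C@H](CC(OC(C)(C)C)O[Al](CC(C)C)CC(C)C)OC(C)(C)O2)ccc1OCc1ccccc1 | intermediate
9 | 2-[(4R,6R)-6-[2-(4-benzyloxy-3-methoxyphenyl)ethyl]-2,2-dimethyl-1,3-dioxan-4-yl]acetaldehyde | COc1cc(CC[C@@H]2C[C@H](CC=O)OC(C)(C)O2)ccc1OCc1ccccc1 | intermediate
10 | ethynylmagnesium bromide | C#C[Mg]Br | starting material
11 | (2RS)-1-[(4S,6R)-6-[2-(4-benzyloxy-3-methoxyphenyl)ethyl]-2,2-dimethyl-1,3-dioxan-4-yl]but-3-yn-2-ol | COc1cc(CC[C@@H]2C[C@H](CC(O)C#C)OC(C)(C)O2)ccc1OCc1ccccc1 | intermediate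
12 | 1-[(4R,6R)-6-[2-(4-benzyloxy-3-methoxyphenyl)ethyl]-2,2-dimethyl-1,3-dioxan-4-yl]but-3-yn-2-one | COc1cc(CC[C@@H]2C[C@H](CC(=O)C#C)OC(C)(C)O2)ccc1OCc1ccccc1 | intermediate
13 | 2,3-bis(trimethylsilyloxy)buta-1,3-diene | C=C(O[Si](C)(C)C)C(=C)O[Si](C)(C)C | starting material
14 | 1-[4,5-bis(trimethylsilyloxy)cyclohexa-1,4-dien-1-yl]-2-[(4R,6R)-6-[2-(4-benzyloxy-3-methoxyphenyl)ethyl]-2,2-dimethyl-1,3-dioxan-4-yl]ethan-1-one | COc1cc(CC[C@@H]2C[C@H](CC(=O)C3=CCC(O[Si](C)(C)C)=C(O[Si](C)(C)C)C3)OC(C)(C)O2)ccc1OCc1ccccc1 | intermediate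
15 | 1-[3,4-bis(trimethylsilyloxy)phenyl]-2-[(4R,6R)-6-[2-(4-benzyloxy-3-methoxyphenyl)ethyl]-2,2-dimethyl-1,3-dioxan-4-yl]ethan-1-one | COc1cc(CC[C@@H]2C[C@H](CC(=O)c3ccc(O[Si](C)(C)C)c(O[Si](C)(C)C)c3)OC(C)(C)O2)ccc1OCc1ccccc1 | intermediate
16 | 2-[(4R,6R)-6-[2-(4-benzyloxy-3-methoxyphenyl)ethyl]-2,2-dimethyl-1,3-dioxan-4-yl]-1-(3,4-dihydroxyphenyl)ethan-1-one | COc1cc(CC[C@@H]2C[C@H](CC(=O)c3ccc(O)c(O)c3)OC(C)(C)O2)ccc1OCc1ccccc1 | intermediate
17 | 1-(3,4-dihydroxyphenyl)-2-[(4R,6R)-6-[2-(4-hydroxy-3-methoxyphenyl)ethyl]-2,2-dimethyl-1,3-dioxan-4-yl]ethan-1-one | COc1cc(CC[C@@H]2C[C@H](CC(=O)c3ccc(O)c(O)c3)OC(C)(C)O2)ccc1O | intermediate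
18 | 4-{(1RS)-1-hydroxy-2-[(4S,6R)-6-[2-(4-hydroxy-3-methoxyphenyl)ethyl]-2,2-dimethyl-1,3-dioxan-4-yl]ethyl}benzene-1,2-diol | COc1cc(CC[C@@H]2C[C@H](CC(O)c3ccc(O)c(O)c3)OC(C)(C)O2)ccc1O | intermediate
19 | 4-{2-[(4S,6R)-6-[2-(4-hydroxy-3-methoxyphenyl)ethyl]-2,2-dimethyl-1,3-dioxan-4-yl]ethyl}benzene-1,2-diol | COc1cc(CC[C@@H]2C[C@H](CCc3ccc(O)c(O)c3)OC(C)(C)O2)ccc1O | intermediate
20 | (3R,5S)-7-(3,4-dihydroxyphenyl)-1-(4-hydroxy-3-methoxyphenyl)heptane-3,5-diol | COc1cc(CC[C@H](C[C@H](CCc2ccc(O)c(O)c2)O)O)ccc1O | intermediate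
21 | (3R,5S)-1-(4-acetoxy-3-methoxyphenyl)-7-(3,4-diacetoxyphenyl)heptane-3,5-diyl diacetate | COc1cc(CC[C@H](C[C@H](CCc2ccc(OC(C)=O)c(OC(C)=O)c2)OC(C)=O)OC(C)=O)ccc1OC(C)=O | intermediate
22 | (3R,5S)-7-(3,4-dihydroxyphenyl)-1-(4-hydroxy-3-methoxyphenyl)heptane-3,5-diyl diacetate | COc1cc(CC[C@H](C[C@H](CCc2ccc(O)c(O)c2)OC(C)=O)OC(C)=O)ccc1O | target

**Total step count:** 12
**Longest linear sequence:** 11 steps (steps 2–12 from compound 3; equally step 1 and steps 3–12 from compound 1)

**Steps most likely to fail**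

Step 8. The cycloaddition of the 2,3-dioxygenated diene with a mono-activated alkyne may be slow, and the β-alkoxy ynone may meanwhile decompose by elimination of the C5 oxygen or by polymerisation. The diene may also hydrolyse, or the DDQ stage may over-oxidise. The fallback gives up the de novo arene construction and sets out from aldehyde 9. Commercial 4-bromo-1,2-bis(benzyloxy)benzene is converted with Mg in THF into [3,4-bis(benzyloxy)phenyl]magnesium bromide F1. Addition of this to 9 at −78 °C should give the tris(benzyl) carbinol (1RS)-1-[3,4-bis(benzyloxy)phenyl]-2-[(4S,6R)-6-[2-(4-benzyloxy-3-methoxyphenyl)ethyl]-2,2-dimethyl-1,3-dioxan-4-yl]ethan-1-ol F2. Hydrogenolysis of F2 (H2, 10% Pd/C, EtOAc–MeOH, AcOH) should cleave the three benzyl ethers and the benzylic C7–O bond and so return to the route at 19.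

Step 9. The deoxygenation may stall at the benzylic carbinol, or the acetonide may be lost early in the acidic medium, which would let the C3 hydroxyl trap the C7 cation as a tetrahydropyran. The fallback activates the benzylic oxygen as an acetate and hydrogenolyses under neutral conditions, setting out from 15. NaBH4 in MeOH at 0 °C should reduce the ketone and strip the silyl groups to give the carbinol 4-{(1RS)-2-[(4S,6R)-6-[2-(4-benzyloxy-3-methoxyphenyl)ethyl]-2,2-dimethyl-1,3-dioxan-4-yl]-1-hydroxyethyl}benzene-1,2-diol F3. Ac2O and pyridine should then give the triacetate 4-{(1RS)-1-acetoxy-2-[(4R,6R)-6-[2-(4-benzyloxy-3-methoxyphenyl)ethyl]-2,2-dimethyl-1,3-dioxan-4-yl]ethyl}-1,2-phenylene diacetate F4. Hydrogenation (H2, 10% Pd/C, EtOAc) should remove the benzylic acetate and the benzyl ether to give 4-{2-[(4S,6R)-6-[2-(4-hydroxy-3-methoxyphenyl)ethyl]-2,2-dimethyl-1,3-dioxan-4-yl]ethyl}-1,2-phenylene diacetate F5. Aqueous methanolic HCl at 40 °C should then cleave the acetonide and the two aryl acetates and return to the route at 20.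

Step 5. The hindered tert-butyl ester may be over-reduced to the primary alcohol or react incompletely. The fallback is full reduction and re-oxidation, setting out from 7. LiAlH4 in THF at 0 °C should give 2-[(4S,6R)-6-[2-(4-benzyloxy-3-methoxyphenyl)ethyl]-2,2-dimethyl-1,3-dioxan-4-yl]ethan-1-ol F6, and Dess–Martin oxidation of F6 should return to the route at 9.

**Further compounds**
F1 | step 8 | [3,4-bis(benzyloxy)phenyl]magnesium bromide | Br[Mg]c1ccc(OCc2ccccc2)c(OCc2ccccc2)c1
F2 | step 8 | (1RS)-1-[3,4-bis(benzyloxy)phenyl]-2-[(4S,6R)-6-[2-(4-benzyloxy-3-methoxyphenyl)ethyl]-2,2-dimethyl-1,3-dioxan-4-yl]ethan-1-ol | COc1cc(CC[C@@H]2C[C@H](CC(O)c3ccc(OCc4ccccc4)c(OCc4ccccc4)c3)OC(C)(C)O2)ccc1OCc1ccccc1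
F3 | step 9 | 4-{(1RS)-2-[(4S,6R)-6-[2-(4-benzyloxy-3-methoxyphenyl)ethyl]-2,2-dimethyl-1,3-dioxan-4-yl]-1-hydroxyethyl}benzene-1,2-diol | COc1cc(CC[C@@H]2C[C@H](CC(O)c3ccc(O)c(O)c3)OC(C)(C)O2)ccc1OCc1ccccc1
F4 | step 9 | 4-{(1RS)-1-acetoxy-2-[(4R,6R)-6-[2-(4-benzyloxy-3-methoxyphenyl)ethyl]-2,2-dimethyl-1,3-dioxan-4-yl]ethyl}-1,2-phenylene diacetate | COc1cc(CC[C@@H]2C[C@H](CC(OC(C)=O)c3ccc(OC(C)=O)c(OC(C)=O)c3)OC(C)(C)O2)ccc1OCc1ccccc1
F5 | step 9 | 4-{2-[(4S,6R)-6-[2-(4-hydroxy-3-methoxyphenyl)ethyl]-2,2-dimethyl-1,3-dioxan-4-yl]ethyl}-1,2-phenylene diacetate | COc1cc(CC[C@@H]2C[C@H](CCc3ccc(OC(C)=O)c(OC(C)=O)c3)OC(C)(C)O2)ccc1O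
F6 | step 5 | 2-[(4S,6R)-6-[2-(4-benzyloxy-3-methoxyphenyl)ethyl]-2,2-dimethyl-1,3-dioxan-4-yl]ethan-1-ol | COc1cc(CC[C@@H]2C[C@H](CCO)OC(C)(C)O2)ccc1OCc1ccccc1
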